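## Structural features

The target is a linear sesquineolignan. Guaiacyl ring A sits on C2 of a 2,3-dihydrobenzofuran (benzo ring B, oxygen ring C), and C5 of ring B sits on C2' of a second 2,3-dihydrobenzofuran (oxygen ring D, benzo ring E) whose C5' carries an (E)-3-hydroxyprop-1-enyl chain; rings B and E each bear a methoxy group next to the ring oxygen (C7, C7'). Each heterocycle has two adjacent stereocentres, C2/C3 and C2'/C3', both pairs trans and of the same absolute sense (2R,3S,2'R,3'S), and C3 and C3' each carry CH2OH. The two pairs are separated by the flat ring B, so neither can steer the other and absolute configuration has to be introduced twice. C2 and C2' are benzylic ether carbons para to an oxygen (the ring A hydroxyl, the ring C oxygen); they ionise in acid, so they are labile but can be set late under thermodynamic control, whereas C3 and C3' cannot be corrected once made. Fragile groups are the free guaiacol (oxidation), the cinnamyl-type allylic alcohol (acid), the CH2OH next to a cationic benzylic carbon (loss of formaldehyde) and the electron-rich arenes in general. The real difficulty is therefore absolute control at the two isolated, non-epimerisable centres C3 and C3'. The key step uses the pattern at C3 (H, C3a of ring B, CH2OH) next to the oxygen-bearing C2 that holds ring A: this is what anti-Markovnikov hydration of the 1,1-disubstituted alkene of a 2-(ring B)allylic alcohol gives when the carbinol carbon is C2, and the same pattern recurs at C3'/C2'.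

## Logic of the disconnections

26 ⇒ 25 ⇒ 23 + 24. The sp2–sp2 bond between C5' of ring E and the propenyl chain is cut, with the allylic hydroxyl masked in 25. The para-oxygenated cinnamyl alcohol is the most acid-sensitive part of 26 and must not be present when rings C and D are closed. Ring E is reduced to a bromoarene that is inert in everything before. The forward coupling must tolerate one phenol and two primary alcohols and keep the E geometry of 24, and the silyl ether of 25 must come off without acid.

23 ⇒ 22 ⇒ 21. Both aryl ether bonds, O1–C2 (ring C) and O1'–C2' (ring D), are cut. Each benzylic carbon carries an aryl ring with a para oxygen, so both bonds can form through stabilised cations and trans is the kinetic and thermodynamic outcome; C2 and C2' need no independent control. Two rings, two stereocentres, three MOM ethers and one acetonide leave the problem in one operation. The demand is that C3 and C3' are already defined and stable to acid, and that closure outruns fragmentation of the cation.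

21 ⇒ 20 ⇒ 19 ⇒ 18 + 10. In unit 2 the primary C–OH is traced back to a C–Si bond (20), and the C3'–H and CH2–Si bonds are then removed to give the alkene and Si–H of 19, which is 18 silylated with 10. This turns C3' into an sp2 carbon and leaves one carbinol centre as the only stereochemical input. The forward hydrosilylation must be 5-endo and syn-selective on a large substrate, and the oxidation must leave aryl bromide, MOM ethers and acetonide alone.

18 ⇒ 17 ⇒ 16 + 7. The C2'–C3' bond is cut between a formyl carbon and an alkenyl carbon. This reuses 7, the building block of unit 1, and reduces unit 2 to an aldehyde on ring B. The existing stereocentres are too remote to direct the addition, so the forward sequence needs a reagent-controlled selection of the (S)-carbinol epimer.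

16 ⇒ 15 ⇒ 14 ⇒ 13. The formyl group is traced to the ring B bromide through the aryllithium, and the 1,3-diol is masked as its acetonide. The bromide is the only handle on ring B that survives the unit 1 sequence unchanged. The forward exchange must be faster than any attack on the MOM ethers or on the dioxane.

13 ⇒ 12 ⇒ 11 ⇒ 9 + 10. The primary C–O bond of unit 1 is traced to C–Si with retention, and the C3–H and CH2–Si bonds of 12 are removed to give 11, the silyl ether of 9 with 10. C3 becomes an alkene carbon and the whole unit 1 stereochemistry reduces to one carbinol centre. The forward step must deliver hydrogen to one alkene face under control of that centre.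

9 ⇒ 8 ⇒ 2 + 7. The C2–C3 bond is cut between an aldehyde carbon and an alkenyl triflate carbon, with the (S)-alcohol taken from the racemate by tartrate-controlled kinetic resolution. Two simple arenes result. The coupling must activate the alkenyl triflate and leave the aryl bromide, and the resolution must discriminate well.

7 ⇒ 6 ⇒ 5 ⇒ 4 ⇒ 3, and 2 ⇒ 1. Enol triflate, MOM ether and ring bromine are removed in turn, leaving the two commercial phenols. The bromination must go para to the free hydroxyl and the enolate must sulfonylate on oxygen.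

## Other disconnections considered

Alternative 1: Both C2–C3 bonds are cut in one stroke, leading to the bis(aryldiazoacetate) A2.
- Forward step: Rh2(S-PTTL)4 (or its enantiomer) lets each carbenoid insert into the neighbouring benzylic ether C–H bond, closing rings C and D, and NaOMe then epimerises C3 and C3' to give the trans,trans triester A1.
- In favour: two rings and four stereocentres arise in one flask. Absolute configuration comes from a catalyst at C2 and C2' with no sacrificial resolution. One hydride reduction of A1 would deliver both CH2OH groups and the allylic alcohol.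
- Against: two donor/acceptor carbenoids must behave on arenes that are electron-rich and ortho-substituted, where oxonium ylide formation at the ether oxygen and addition to the guaiacyl rings compete. The second insertion takes place next to stereocentres already present. A wrongly set C2 cannot be repaired, because methoxide only corrects C3. The aryl silyl ether and the acrylate are both exposed to methoxide.
- Comparison: structurally it makes C2–C3 where the chosen plan makes C3–H. Mechanistically it relies on a concerted insertion under catalyst control where the chosen plan relies on substrate-controlled hydrometalation followed by a self-correcting closure. On step economy and on avoiding a resolution this alternative is the better one. The chosen plan is the more forgiving, because its irreversible stereo-defining event is controlled by an adjacent centre of known configuration and its ring closure is reversible.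

Alternative 2: Ring D is cut at C2'–C3' and O1'–C2', giving the ring E sulfone A4 and the unit 1 sulfonium salt A5.
- Forward step: KOH eliminates sulfinate from A4 and deprotonates A5; C–C bond formation at the methide carbon is followed by displacement of the sulfide by the phenoxide, giving the bromide A3.
- In favour: a finished unit 1 is joined convergently to ring E, two bonds form under mild base, and the trans arrangement is intrinsic to the addition–displacement sequence. All protecting groups are silyl, so no acid is needed at the end; on that point it is better than the chosen plan. The bromide endgame from A3 is the same as from 23, so there the two are equal.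
- Against: nothing fixes the absolute sense of the new C2'/C3' pair relative to unit 1 unless a chiral sulfide is built into A5, so two trans diastereomers must be expected. The disconnection also solves only ring D, and A5 still has to be made by another method. An electron-rich benzylic sulfonium salt may ionise or rearrange.
- Comparison: the longest linear sequence would be shorter (better). The stereochemical argument is weaker than 1,2-induction from a carbinol centre of defined configuration.

Alternative 3: O1–C2 of ring C is cut, leading to the diphenol A7 in which C3 already exists.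
- Forward step: Ag2O (or DDQ) oxidises ring A of A7 to the quinone-methide stage and the ring B phenol adds to the exocyclic carbon, giving the aldehyde A6.
- In favour: closure is neutral and biomimetic. C3 can be set beforehand by an auxiliary-controlled alkylation without resolution, which is better on material economy. A6 already carries the formyl group for unit 2 and a free ring A phenol, so no bromide-to-aldehyde exchange is needed, which is also better.
- Against: the trans/cis outcome is kinetic and not self-correcting. The oxidised intermediate can tautomerise to a stilbene, erasing C3, or be trapped intermolecularly. The tactic also needs a free para phenol; for ring D that oxygen is the ring C oxygen, so the same step cannot be repeated on unit 2 once ring C is closed.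
- Comparison: step count per unit is about equal. The chosen plan generates the benzylic cation from a free or an etherified para oxygen alike, so one operation serves both units, and its closure is reversible.

Key step: step 8

Remarks on the chemistry (assumptions):
- Stereochemical check of the key-step pair: 11 is (S) at the carbinol carbon and 12 is (4R,5R) with the two aryl groups cis on the silacycle, which is what "2,3-syn" means here. C4 of 12 has the spatial arrangement of (3S) in 26; the letter differs only because CH2Si outranks the carbinol carbon. No change to either structure was needed.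
- The 2-aryl substrate is assumed to show the syn preference established for 2-alkyl allylic hydrosilyl ethers.
- 24 is taken as a catalogue reagent.

## Route

Step 1
Reactants: 1 vanillin (4-hydroxy-3-methoxybenzaldehyde)
Product: 2 3-methoxy-4-(methoxymethoxy)benzaldehyde
Conditions: MOMCl, iPr2NEt, CH2Cl2, 0 °C → rt
Reagents that add atoms: chloromethyl methyl ether, COCCl
Why: O-alkylation of the phenol (MOM protection); the acetal survives base, organometallics, peroxide and fluoride and is removed only in step 17.

Step 2
Reactants: 3 1-(2-hydroxy-3-methoxyphenyl)ethanone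
Product: 4 1-(5-bromo-2-hydroxy-3-methoxyphenyl)ethanone
Conditions: NBS, MeCN, 0 °C → rt
Reagents that add atoms: N-bromosuccinimide, O=C1CCC(=O)N1Br
Why: Electrophilic aromatic bromination; the free hydroxyl is the strongest director, both its ortho positions are occupied and its para position (C5) is also meta to the acetyl group.

Step 3
Reactants: 4 1-(5-bromo-2-hydroxy-3-methoxyphenyl)ethanone
Product: 5 1-[5-bromo-3-methoxy-2-(methoxymethoxy)phenyl]ethanone
Conditions: MOMCl, iPr2NEt, CH2Cl2, 0 → 40 °C
Reagents that add atoms: chloromethyl methyl ether, COCCl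
Why: MOM protection of the hydrogen-bonded phenol; gentle heating overcomes the chelation, and the ketone has no competing nucleophilic site.

Step 4
Reactants: 5 1-[5-bromo-3-methoxy-2-(methoxymethoxy)phenyl]ethanone
Product: 7 1-[5-bromo-3-methoxy-2-(methoxymethoxy)phenyl]ethenyl trifluoromethanesulfonate, via potassium enolate 6 (not isolated)
Conditions: KN(SiMe3)2, THF, −78 °C; PhNTf2, −78 → 0 °C
Reagents that add atoms: N-phenylbis(trifluoromethanesulfonimide), O=S(=O)(N(c1ccccc1)S(=O)(=O)C(F)(F)F)C(F)(F)F
Why: Enol triflate formation; the methyl group is the only enolisable position, the potassium enolate is sulfonylated on oxygen, and an amide base does not exchange the aryl bromide.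

Step 5
Reactants: 2 3-methoxy-4-(methoxymethoxy)benzaldehyde; 7 1-[5-bromo-3-methoxy-2-(methoxymethoxy)phenyl]ethenyl trifluoromethanesulfonate
Product: 8 rac-2-[5-bromo-3-methoxy-2-(methoxymethoxy)phenyl]-1-[3-methoxy-4-(methoxymethoxy)phenyl]prop-2-en-1-ol
Conditions: CrCl2 (4 equiv), NiCl2 (2 mol %), DMF, rt
Reagents that add atoms: none
Why: Nozaki–Hiyama–Kishi coupling; zerovalent nickel formed in the flask inserts into the alkenyl C–OTf bond, transmetallation to trivalent chromium gives a nucleophile that adds only to the aldehyde, and alkenyl triflates react well before aryl bromides at low nickel loading, so the C–Br bond should remain; the carbinol centre forms racemic.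

Step 6
Reactants: 8 rac-2-[5-bromo-3-methoxy-2-(methoxymethoxy)phenyl]-1-[3-methoxy-4-(methoxymethoxy)phenyl]prop-2-en-1-ol
Product: 9 (1S)-2-[5-bromo-3-methoxy-2-(methoxymethoxy)phenyl]-1-[3-methoxy-4-(methoxymethoxy)phenyl]prop-2-en-1-ol
Conditions: Ti(OiPr)4 (0.25 equiv), D-(−)-DIPT (0.3 equiv), t-BuOOH (0.6 equiv), 4 Å MS, CH2Cl2, −20 °C
Reagents that add atoms: none
Why: Sharpless kinetic resolution of a secondary allylic alcohol with a 2-substituted alkene; with the D-tartrate the oxidant arrives on the face where the (R)-alcohol has only its carbinol hydrogen, so that enantiomer is epoxidised fast, whereas in the (S)-alcohol ring A blocks this face and 9 is left behind.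

Step 7
Reactants: 9 (1S)-2-[5-bromo-3-methoxy-2-(methoxymethoxy)phenyl]-1-[3-methoxy-4-(methoxymethoxy)phenyl]prop-2-en-1-ol; 10 chlorodimethylsilane
Product: 11 {[(1S)-2-[5-bromo-3-methoxy-2-(methoxymethoxy)phenyl]-1-[3-methoxy-4-(methoxymethoxy)phenyl]prop-2-en-1-yl]oxy}dimethylsilane
Conditions: Et3N, DMAP (cat.), CH2Cl2, 0 °C; filtered and used crude
Reagents that add atoms: none
Why: O-silylation of the secondary alcohol by the chlorosilane; the Si–H bond is untouched under amine base and the moisture-sensitive ether is taken on directly.

Step 8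
Reactants: 11 {[(1S)-2-[5-bromo-3-methoxy-2-(methoxymethoxy)phenyl]-1-[3-methoxy-4-(methoxymethoxy)phenyl]prop-2-en-1-yl]oxy}dimethylsilane
Product: 12 (4R,5R)-4-[5-bromo-3-methoxy-2-(methoxymethoxy)phenyl]-5-[3-methoxy-4-(methoxymethoxy)phenyl]-2,2-dimethyl-1,2-oxasilolane (aryl groups cis)
Conditions: Pt2(dvtms)3 (0.5 mol %; dvtms = 1,3-divinyltetramethyldisiloxane), toluene (0.05 M), rt → 50 °C
Reagents that add atoms: none
Why: Tethered hydrosilylation: the Si–H bond of 11 adds oxidatively to zerovalent platinum, the 1,1-disubstituted alkene inserts into Pt–H so that hydrogen goes to the internal carbon (future C3) and platinum to the terminal CH2, and C–Si reductive elimination releases 12 and the catalyst. The closest known reaction is the platinum-catalysed cyclisation of hydrodimethylsilyl ethers of 2-alkyl allylic alcohols, which after oxidation gives 2,3-syn 1,3-diols; here the 2-substituent is aryl. The 1,2-oxasilolane closes in the 5-endo mode, both alkene carbons ending inside the ring, since the 4-exo alternative would require a strained four-membered silacycle. The one new stereocentre (C4 of 12, future C3) is set by 1,2-induction from the carbinol carbon: to avoid A(1,2) strain the carbinol C–H lies near the alkene plane beside ring B, the O–Si–H arm occupies one face and ring A the other, so hydrogen is delivered to the face syn to oxygen and the two aryl groups end cis on the ring. The bulky ortho-disubstituted ring B should make this bias larger than that of a methyl group. Regioselectivity (silicon on the terminal carbon) follows from the tether length and the steric bias of a 1,1-disubstituted alkene, and chemoselectivity from the inertness of aryl bromide and MOM ethers to zerovalent platinum at this temperature and from dilution. The absolute configuration of C3 thus derives entirely from the (S)-carbinol centre kept in step 6.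

Step 9
Reactants: 12 (4R,5R)-4-[5-bromo-3-methoxy-2-(methoxymethoxy)phenyl]-5-[3-methoxy-4-(methoxymethoxy)phenyl]-2,2-dimethyl-1,2-oxasilolane
Product: 13 (1R,2S)-2-[5-bromo-3-methoxy-2-(methoxymethoxy)phenyl]-1-[3-methoxy-4-(methoxymethoxy)phenyl]propane-1,3-diol (syn)
Conditions: 30% H2O2, KF, KHCO3, THF/MeOH (1:1), rt → 40 °C
Reagents that add atoms: hydrogen peroxide, OO
Why: Tamao oxidation; hydroperoxide and fluoride give a hypervalent silicate, the primary alkyl group migrates from silicon to oxygen with retention and the Si–O bonds hydrolyse, so C3 is not touched and aryl bromide and MOM ethers are inert.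

Step 10
Reactants: 13 (1R,2S)-2-[5-bromo-3-methoxy-2-(methoxymethoxy)phenyl]-1-[3-methoxy-4-(methoxymethoxy)phenyl]propane-1,3-diol
Product: 14 (4R,5S)-5-[5-bromo-3-methoxy-2-(methoxymethoxy)phenyl]-4-[3-methoxy-4-(methoxymethoxy)phenyl]-2,2-dimethyl-1,3-dioxane
Conditions: 2-methoxypropene, PPTS (cat.), CH2Cl2, 0 °C; Et3N
Reagents that add atoms: 2-methoxypropene, C=C(C)OC
Why: Acetonide formation by acetal exchange under buffered acid at 0 °C, too mild to ionise the benzylic alcohol or cleave MOM ethers; the dioxane masks both hydroxyls for the lithium, chromium and titanium steps and falls off in step 17.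

Step 11
Reactants: 14 (4R,5S)-5-[5-bromo-3-methoxy-2-(methoxymethoxy)phenyl]-4-[3-methoxy-4-(methoxymethoxy)phenyl]-2,2-dimethyl-1,3-dioxane
Product: 16 3-methoxy-5-[(4R,5S)-4-[3-methoxy-4-(methoxymethoxy)phenyl]-2,2-dimethyl-1,3-dioxan-5-yl]-4-(methoxymethoxy)benzaldehyde, via aryllithium 15 (not isolated)
Conditions: n-BuLi, THF, −78 °C; DMF, −78 → 0 °C; aq. NH4Cl
Reagents that add atoms: N,N-dimethylformamide, CN(C)C=O
Why: Lithium–bromine exchange followed by formylation with DMF; exchange at −78 °C is faster than any deprotonation, the lithiated position has no ortho leaving group, and acetals are inert to the aryllithium.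

Step 12
Reactants: 16 3-methoxy-5-[(4R,5S)-4-[3-methoxy-4-(methoxymethoxy)phenyl]-2,2-dimethyl-1,3-dioxan-5-yl]-4-(methoxymethoxy)benzaldehyde; 7 1-[5-bromo-3-methoxy-2-(methoxymethoxy)phenyl]ethenyl trifluoromethanesulfonate
Product: 17 (1RS)-2-[5-bromo-3-methoxy-2-(methoxymethoxy)phenyl]-1-{3-methoxy-5-[(4R,5S)-4-[3-methoxy-4-(methoxymethoxy)phenyl]-2,2-dimethyl-1,3-dioxan-5-yl]-4-(methoxymethoxy)phenyl}prop-2-en-1-ol (both carbinol epimers)
Conditions: CrCl2 (4 equiv), NiCl2 (2 mol %), DMF, rt
Reagents that add atoms: none
Why: Second Nozaki–Hiyama–Kishi coupling with the same triflate; acetonide and MOM ethers are inert to divalent chromium, and the remote dioxane centres give no facial bias, so both carbinol epimers are expected in similar amounts.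

Step 13
Reactants: 17 (1RS)-2-[5-bromo-3-methoxy-2-(methoxymethoxy)phenyl]-1-{3-methoxy-5-[(4R,5S)-4-[3-methoxy-4-(methoxymethoxy)phenyl]-2,2-dimethyl-1,3-dioxan-5-yl]-4-(methoxymethoxy)phenyl}prop-2-en-1-ol
Product: 18 (1S)-2-[5-bromo-3-methoxy-2-(methoxymethoxy)phenyl]-1-{3-methoxy-5-[(4R,5S)-4-[3-methoxy-4-(methoxymethoxy)phenyl]-2,2-dimethyl-1,3-dioxan-5-yl]-4-(methoxymethoxy)phenyl}prop-2-en-1-ol
Conditions: Ti(OiPr)4 (0.25 equiv), D-(−)-DIPT (0.3 equiv), t-BuOOH (0.6 equiv), 4 Å MS, CH2Cl2, −20 °C
Reagents that add atoms: none
Why: Sharpless kinetic resolution applied to an epimeric pair; the epimers differ only at the reacting carbinol, far from the dioxane centres, so the tartrate complex should treat them as it treats the enantiomers of 8, consuming the (R)-carbinol epimer and leaving 18.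

Step 14
Reactants: 18 (1S)-2-[5-bromo-3-methoxy-2-(methoxymethoxy)phenyl]-1-{3-methoxy-5-[(4R,5S)-4-[3-methoxy-4-(methoxymethoxy)phenyl]-2,2-dimethyl-1,3-dioxan-5-yl]-4-(methoxymethoxy)phenyl}prop-2-en-1-ol; 10 chlorodimethylsilane
Product: 19 O-(dimethylsilyl) ether of 18, (1S) at the silyloxy carbon, dioxane (4R,5S)
Conditions: Et3N, DMAP (cat.), CH2Cl2, 0 °C; filtered and used crude
Reagents that add atoms: none
Why: O-silylation as in step 7; the only free hydroxyl is the allylic one.

Step 15
Reactants: 19 O-(dimethylsilyl) ether of 18
Product: 20 (4R,5R)-4-[5-bromo-3-methoxy-2-(methoxymethoxy)phenyl]-5-{3-methoxy-5-[(4R,5S)-4-[3-methoxy-4-(methoxymethoxy)phenyl]-2,2-dimethyl-1,3-dioxan-5-yl]-4-(methoxymethoxy)phenyl}-2,2-dimethyl-1,2-oxasilolane (aryl groups cis on the silacycle)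
Conditions: Pt2(dvtms)3 (0.5 mol %), toluene (0.05 M), rt → 50 °C
Reagents that add atoms: none
Why: The same 5-endo tethered hydrosilylation as step 8; C3' is set by 1,2-induction from the adjacent (S)-carbinol through the A(1,2)-minimised conformer, and the distant unit 1 centres should not interfere.

Step 16
Reactants: 20 the oxasilolane of step 15
Product: 21 (1R,2S)-2-[5-bromo-3-methoxy-2-(methoxymethoxy)phenyl]-1-{3-methoxy-5-[(4R,5S)-4-[3-methoxy-4-(methoxymethoxy)phenyl]-2,2-dimethyl-1,3-dioxan-5-yl]-4-(methoxymethoxy)phenyl}propane-1,3-diol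
Conditions: 30% H2O2, KF, KHCO3, THF/MeOH (1:1), rt → 40 °C
Reagents that add atoms: hydrogen peroxide, OO
Why: Tamao oxidation with retention at the migrating primary carbon; no aldehyde is present at this stage, and the acetonide is stable to basic peroxide.

Step 17
Reactants: 21 the diol of step 16
Product: 23 4-[(2R,3S)-5-[(2R,3S)-5-bromo-3-(hydroxymethyl)-7-methoxy-2,3-dihydro-1-benzofuran-2-yl]-3-(hydroxymethyl)-7-methoxy-2,3-dihydro-1-benzofuran-2-yl]-2-methoxyphenol, via heptol 22 (not isolated)
Conditions: 3 M aq. HCl, MeOH/THF (2:1), 45 °C, 0.01 M, argon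
Reagents that add atoms: none
Why: Acid-catalysed acetal cleavage followed by SN1 cycloetherification; each benzylic alcohol para to an oxygen ionises to a quinone-methide-like cation that the neighbouring phenol captures in a five-membered closure (5-exo with respect to the exocyclic cationic double bond), ring A adding anti to the CH2OH group on C3 and ring B anti to that on C3'. The closure is reversible in acid and C3 and C3' cannot ionise, so both rings should settle trans with C2 and C2' re-set, giving (2R,3S,2'R,3'S).

Step 18
Reactants: 23 the bromide of step 17; 24 (E)-tert-butyldimethyl{[3-(4,4,5,5-tetramethyl-1,3,2-dioxaborolan-2-yl)prop-2-en-1-yl]oxy}silane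
Product: 25 tert-butyldimethylsilyl ether of 26 at the allylic hydroxyl
Conditions: Pd(OAc)2 (5 mol %), SPhos (10 mol %), K3PO4, THF/H2O (10:1), 60 °C
Reagents that add atoms: none
Why: Suzuki–Miyaura coupling; the electron-rich biaryl phosphine enables oxidative addition of zerovalent palladium into the electron-rich aryl bromide, the alkenyl group is transferred with retention of the E geometry, and free phenol and primary alcohols are tolerated under phosphate base.

Step 19
Reactants: 25 tert-butyldimethylsilyl ether of 26
Product: 26 4-[(2R,3S)-3-(hydroxymethyl)-5-[(2R,3S)-3-(hydroxymethyl)-5-[(E)-3-hydroxyprop-1-en-1-yl]-7-methoxy-2,3-dihydro-1-benzofuran-2-yl]-7-methoxy-2,3-dihydro-1-benzofuran-2-yl]-2-methoxyphenol (target)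
Conditions: Bu4NF, AcOH, THF, 0 °C → rt
Reagents that add atoms: none
Why: Fluoride desilylation of the primary silyl ether, buffered with acetic acid so that neither a phenolate nor an acid is present to endanger the guaiacol or the allylic alcohol; no stereocentre is touched.

## Compound list

1 | vanillin | COc1cc(C=O)ccc1O | starting material
2 | 3-methoxy-4-(methoxymethoxy)benzaldehyde | COCOc1ccc(C=O)cc1OC | intermediate
3 | 1-(2-hydroxy-3-methoxyphenyl)ethanone | CC(=O)c1cccc(OC)c1O | starting material
4 | 1-(5-bromo-2-hydroxy-3-methoxyphenyl)ethanone | CC(=O)c1cc(Br)cc(OC)c1O | intermediate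
5 | 1-[5-bromo-3-methoxy-2-(methoxymethoxy)phenyl]ethanone | CC(=O)c1cc(Br)cc(OC)c1OCOC | intermediate
6 | potassium enolate of 5 | C=C([O-])c1cc(Br)cc(OC)c1OCOC.[K+] | intermediate (not isolated)
7 | 1-[5-bromo-3-methoxy-2-(methoxymethoxy)phenyl]ethenyl trifluoromethanesulfonate | C=C(OS(=O)(=O)C(F)(F)F)c1cc(Br)cc(OC)c1OCOC | intermediate
8 | rac-2-[5-bromo-3-methoxy-2-(methoxymethoxy)phenyl]-1-[3-methoxy-4-(methoxymethoxy)phenyl]prop-2-en-1-ol | COc1cc(C(O)C(=C)c2cc(Br)cc(OC)c2OCOC)ccc1OCOC | intermediate
9 | (1S)-2-[5-bromo-3-methoxy-2-(methoxymethoxy)phenyl]-1-[3-methoxy-4-(methoxymethoxy)phenyl]prop-2-en-1-ol | COc1cc([C@@H](C(=C)c2cc(Br)cc(OC)c2OCOC)O)ccc1OCOC | intermediate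
10 | chlorodimethylsilane | C[SiH](C)Cl | starting material
11 | {[(1S)-2-[5-bromo-3-methoxy-2-(methoxymethoxy)phenyl]-1-[3-methoxy-4-(methoxymethoxy)phenyl]prop-2-en-1-yl]oxy}dimethylsilane | COc1cc([C@@H](C(=C)c2cc(Br)cc(OC)c2OCOC)O[SiH](C)C)ccc1OCOC | intermediate
12 | (4R,5R)-4-[5-bromo-3-methoxy-2-(methoxymethoxy)phenyl]-5-[3-methoxy-4-(methoxymethoxy)phenyl]-2,2-dimethyl-1,2-oxasilolane | COc1cc([C@@H]2O[Si](C)(C)C[C@@H]2c3cc(Br)cc(OC)c3OCOC)ccc1OCOC | intermediate
13 | (1R,2S)-2-[5-bromo-3-methoxy-2-(methoxymethoxy)phenyl]-1-[3-methoxy-4-(methoxymethoxy)phenyl]propane-1,3-diol | COc1cc([C@H](O)[C@H](CO)c2cc(Br)cc(OC)c2OCOC)ccc1OCOC | intermediate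
14 | (4R,5S)-5-[5-bromo-3-methoxy-2-(methoxymethoxy)phenyl]-4-[3-methoxy-4-(methoxymethoxy)phenyl]-2,2-dimethyl-1,3-dioxane | COc1cc([C@@H]2OC(C)(C)OC[C@@H]2c3cc(Br)cc(OC)c3OCOC)ccc1OCOC | intermediate
15 | aryllithium from 14 (Li in place of Br) | COc1cc([C@@H]2OC(C)(C)OC[C@@H]2c3cc([Li])cc(OC)c3OCOC)ccc1OCOC | intermediate (not isolated)
16 | 3-methoxy-5-[(4R,5S)-4-[3-methoxy-4-(methoxymethoxy)phenyl]-2,2-dimethyl-1,3-dioxan-5-yl]-4-(methoxymethoxy)benzaldehyde | COc1cc([C@@H]2OC(C)(C)OC[C@@H]2c3cc(C=O)cc(OC)c3OCOC)ccc1OCOC | intermediate
17 | allylic alcohol from 16 and 7, both carbinol epimers, dioxane (4R,5S) | COc1cc([C@@H]2OC(C)(C)OC[C@@H]2c3cc(C(O)C(=C)c4cc(Br)cc(OC)c4OCOC)cc(OC)c3OCOC)ccc1OCOC | intermediate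
18 | (1S)-carbinol epimer of 17 | COc1cc([C@@H]2OC(C)(C)OC[C@@H]2c3cc([C@@H](C(=C)c4cc(Br)cc(OC)c4OCOC)O)cc(OC)c3OCOC)ccc1OCOC | intermediate
19 | O-(dimethylsilyl) ether of 18 | COc1cc([C@@H]2OC(C)(C)OC[C@@H]2c3cc([C@@H](C(=C)c4cc(Br)cc(OC)c4OCOC)O[SiH](C)C)cc(OC)c3OCOC)ccc1OCOC | intermediate
20 | (4R,5R)-cis-oxasilolane of unit 2 carrying the (4R,5S)-dioxane of unit 1 | COc1cc([C@@H]2OC(C)(C)OC[C@@H]2c3cc([C@@H]4O[Si](C)(C)C[C@@H]4c5cc(Br)cc(OC)c5OCOC)cc(OC)c3OCOC)ccc1OCOC | intermediate
21 | (1R,2S)-syn-1,3-diol of unit 2 carrying the (4R,5S)-dioxane of unit 1 | COc1cc([C@@H]2OC(C)(C)OC[C@@H]2c3cc([C@H](O)[C@H](CO)c4cc(Br)cc(OC)c4OCOC)cc(OC)c3OCOC)ccc1OCOC | intermediate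
22 | fully deprotected heptol, (1R,2S) in both propanediol units | COc1cc([C@H](O)[C@H](CO)c2cc([C@H](O)[C@H](CO)c3cc(Br)cc(OC)c3O)cc(OC)c2O)ccc1O | intermediate (not isolated)
23 | 4-[(2R,3S)-5-[(2R,3S)-5-bromo-3-(hydroxymethyl)-7-methoxy-2,3-dihydro-1-benzofuran-2-yl]-3-(hydroxymethyl)-7-methoxy-2,3-dihydro-1-benzofuran-2-yl]-2-methoxyphenol | COc1cc([C@@H]2Oc3c(OC)cc([C@@H]4Oc5c(OC)cc(Br)cc5[C@H]4CO)cc3[C@H]2CO)ccc1O | intermediate
24 | (E)-tert-butyldimethyl{[3-(4,4,5,5-tetramethyl-1,3,2-dioxaborolan-2-yl)prop-2-en-1-yl]oxy}silane | CC(C)(C)[Si](C)(C)OC/C=C/B1OC(C)(C)C(C)(C)O1 | starting material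
25 | tert-butyldimethylsilyl ether of 26 at the allylic hydroxyl | COc1cc([C@@H]2Oc3c(OC)cc([C@@H]4Oc5c(OC)cc(/C=C/CO[Si](C)(C)C(C)(C)C)cc5[C@H]4CO)cc3[C@H]2CO)ccc1O | intermediate
26 | 4-[(2R,3S)-3-(hydroxymethyl)-5-[(2R,3S)-3-(hydroxymethyl)-5-[(E)-3-hydroxyprop-1-en-1-yl]-7-methoxy-2,3-dihydro-1-benzofuran-2-yl]-7-methoxy-2,3-dihydro-1-benzofuran-2-yl]-2-methoxyphenol | COc1cc([C@@H]2Oc3c(OC)cc([C@@H]4Oc5c(OC)cc(/C=C/CO)cc5[C@H]4CO)cc3[C@H]2CO)ccc1O | target

## Step count and least certain steps

Total: 19 steps. Longest linear sequence: 18 steps (3 → 26, steps 2 to 19).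

Step 8 (key step; the same operation recurs in step 15). The most likely failure is poor facial selectivity in the hydrometalation: an aryl group on the alkene can twist and weaken the A(1,2) bias that an alkyl group gives. Dehydrogenative silylation or migration of the double bond towards oxygen may also compete. Fallback, from 9 and back at 13:
- Silylation with TBSCl/imidazole gives the tert-butyldimethylsilyl ether F1.
- Hydroboration with catecholborane catalysed by RhCl(PPh3)3, which is syn-selective for silyl ethers of 2-substituted allylic alcohols, gives the primary catechol boronate F2.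
- NaOH/H2O2 converts it into the mono-silylated syn-diol F3, and Bu4NF then gives 13.

Step 17. The most likely failure is fragmentation of a benzylic cation with loss of formaldehyde, or intermolecular capture of the cations, because four deprotections and two ring closures are asked of one flask. Fallback, from 13 and back at 23, closing the rings one at a time:
- Aqueous HCl in MeOH closes ring C alone to give the bromophenol F4, and MOMCl/iPr2NEt gives the bis-MOM ether F5.
- Lithium–bromine exchange to the aryllithium F6 and DMF give the aldehyde F7.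
- Coupling with 7 as in step 12 gives the epimeric allylic alcohols F8, and resolution as in step 13 leaves the (S)-alcohol F9.
- Silylation with 10 gives the hydrosilyl ether F10, platinum-catalysed cyclisation the oxasilolane F11, and Tamao oxidation the diol F12.
- A last acid treatment, which now removes three MOM groups and closes only ring D, gives 23.

Step 6. The most likely failure is a low selectivity factor caused by crowding of the titanium–tartrate complex by two aryl groups, or ionisation of the doubly activated carbinol by tetravalent titanium with loss of enantiopurity; at best half the material is used. Fallback, from 8 and back at 9: oxidation with MnO2 gives the enone F13, which is reduced with catecholborane and a B-methyl oxazaborolidine (CBS reduction). The catalyst enantiomer is chosen to give the (S)-alcohol.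

Step 13. The most likely failure is incomplete discrimination between the epimers, which would carry the wrong carbinol epimer into C3', together with the loss of half of an advanced intermediate. Fallback, from 17 and back at 18: MnO2 oxidation gives the enone F14, and the same oxazaborolidine reduction converts both epimers into 18.

Step 5. The most likely failure is oxidative addition of zerovalent nickel into the aryl C–Br bond, or hydrolysis or elimination of the electron-rich α-aryl vinyl triflate before it couples. Fallback, from 5 and back at 8, replacing nickel/chromium by main-group chemistry: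
- Hydrazine hydrate gives the hydrazone F15, and iodine with tetramethylguanidine converts it into the alkenyl iodide F16.
- Iodine–magnesium exchange with iPrMgCl·LiCl at −40 °C, which leaves an aryl bromide alone, gives the alkenylmagnesium chloride F17; this is added to 2 to give 8.

## Further compounds

F1 | step 8 | tert-butyldimethylsilyl ether of 9 | COc1cc([C@@H](C(=C)c2cc(Br)cc(OC)c2OCOC)O[Si](C)(C)C(C)(C)C)ccc1OCOC
F2 | step 8 | primary catechol boronate from hydroboration of F1, syn | COc1cc([C@H](O[Si](C)(C)C(C)(C)C)[C@H](CB2Oc3ccccc3O2)c4cc(Br)cc(OC)c4OCOC)ccc1OCOC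
F3 | step 8 | 1-O-tert-butyldimethylsilyl ether of 13 | COc1cc([C@H](O[Si](C)(C)C(C)(C)C)[C@H](CO)c2cc(Br)cc(OC)c2OCOC)ccc1OCOC
F4 | step 17 | 4-[(2R,3S)-5-bromo-3-(hydroxymethyl)-7-methoxy-2,3-dihydro-1-benzofuran-2-yl]-2-methoxyphenol | COc1cc([C@@H]2Oc3c(OC)cc(Br)cc3[C@H]2CO)ccc1O
F5 | step 17 | bis-MOM ether of F4 | COc1cc([C@@H]2Oc3c(OC)cc(Br)cc3[C@H]2COCOC)ccc1OCOC
F6 | step 17 | aryllithium from F5 | COc1cc([C@@H]2Oc3c(OC)cc([Li])cc3[C@H]2COCOC)ccc1OCOC
F7 | step 17 | (2R,3S)-7-methoxy-2-[3-methoxy-4-(methoxymethoxy)phenyl]-3-(methoxymethoxymethyl)-2,3-dihydro-1-benzofuran-5-carbaldehyde | COc1cc([C@@H]2Oc3c(OC)cc(C=O)cc3[C@H]2COCOC)ccc1OCOC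
F8 | step 17 | allylic alcohol from F7 and 7, both carbinol epimers | COc1cc([C@@H]2Oc3c(OC)cc(C(O)C(=C)c4cc(Br)cc(OC)c4OCOC)cc3[C@H]2COCOC)ccc1OCOC
F9 | step 17 | (S)-carbinol epimer of F8 | COc1cc([C@@H]2Oc3c(OC)cc([C@@H](C(=C)c4cc(Br)cc(OC)c4OCOC)O)cc3[C@H]2COCOC)ccc1OCOC
F10 | step 17 | O-(dimethylsilyl) ether of F9 | COc1cc([C@@H]2Oc3c(OC)cc([C@@H](C(=C)c4cc(Br)cc(OC)c4OCOC)O[SiH](C)C)cc3[C@H]2COCOC)ccc1OCOC
F11 | step 17 | (4R,5R)-cis-oxasilolane from F10 | COc1cc([C@@H]2Oc3c(OC)cc([C@@H]4O[Si](C)(C)C[C@@H]4c5cc(Br)cc(OC)c5OCOC)cc3[C@H]2COCOC)ccc1OCOC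
F12 | step 17 | (1R,2S)-syn-1,3-diol from F11 | COc1cc([C@@H]2Oc3c(OC)cc([C@H](O)[C@H](CO)c4cc(Br)cc(OC)c4OCOC)cc3[C@H]2COCOC)ccc1OCOC
F13 | step 6 | 2-[5-bromo-3-methoxy-2-(methoxymethoxy)phenyl]-1-[3-methoxy-4-(methoxymethoxy)phenyl]prop-2-en-1-one | COc1cc(C(=O)C(=C)c2cc(Br)cc(OC)c2OCOC)ccc1OCOC
F14 | step 13 | enone from oxidation of 17 | COc1cc([C@@H]2OC(C)(C)OC[C@@H]2c3cc(C(=O)C(=C)c4cc(Br)cc(OC)c4OCOC)cc(OC)c3OCOC)ccc1OCOC
F15 | step 5 | hydrazone of 5 | CC(=NN)c1cc(Br)cc(OC)c1OCOC
F16 | step 5 | 5-bromo-1-(1-iodoethenyl)-3-methoxy-2-(methoxymethoxy)benzene | C=C(I)c1cc(Br)cc(OC)c1OCOC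
F17 | step 5 | {1-[5-bromo-3-methoxy-2-(methoxymethoxy)phenyl]ethenyl}magnesium chloride | C=C([Mg]Cl)c1cc(Br)cc(OC)c1OCOC
A1 | alternative 1 | trans,trans bis-dihydrobenzofuran triester, ring A triisopropylsilyl ether | COc1cc([C@@H]2Oc3c(OC)cc([C@@H]4Oc5c(OC)cc(/C=C/C(=O)OC)cc5[C@H]4C(=O)OC)cc3[C@H]2C(=O)OC)ccc1O[Si](C(C)C)(C(C)C)C(C)C
A2 | alternative 1 | bis(aryldiazoacetate) with two benzylic aryl ether links | COc1cc(COc2c(OC)cc(COc3c(OC)cc(/C=C/C(=O)OC)cc3C(=[N+]=[N-])C(=O)OC)cc2C(=[N+]=[N-])C(=O)OC)ccc1O[Si](C(C)C)(C(C)C)C(C)C
A3 | alternative 2 | tris(triisopropylsilyl)-protected bis-dihydrobenzofuran aryl bromide | COc1cc([C@@H]2Oc3c(OC)cc([C@@H]4Oc5c(OC)cc(Br)cc5[C@H]4CO[Si](C(C)C)(C(C)C)C(C)C)cc3[C@H]2CO[Si](C(C)C)(C(C)C)C(C)C)ccc1O[Si](C(C)C)(C(C)C)C(C)C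
A4 | alternative 2 | 4-bromo-2-methoxy-6-[1-(4-methylphenylsulfonyl)-2-(triisopropylsilyloxy)ethyl]phenol | COc1cc(Br)cc(C(CO[Si](C(C)C)(C(C)C)C(C)C)S(=O)(=O)c2ccc(C)cc2)c1O
A5 | alternative 2 | dimethylsulfonium bromide of the silyl-protected unit 1 benzyl group | COc1cc([C@@H]2Oc3c(OC)cc(C[S+](C)C)cc3[C@H]2CO[Si](C(C)C)(C(C)C)C(C)C)ccc1O[Si](C(C)C)(C(C)C)C(C)C.[Br-]
A6 | alternative 3 | (2R,3S)-2-(4-hydroxy-3-methoxyphenyl)-7-methoxy-3-(triisopropylsilyloxymethyl)-2,3-dihydro-1-benzofuran-5-carbaldehyde | COc1cc([C@@H]2Oc3c(OC)cc(C=O)cc3[C@H]2CO[Si](C(C)C)(C(C)C)C(C)C)ccc1O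
A7 | alternative 3 | 4-hydroxy-3-[(2S)-1-(4-hydroxy-3-methoxyphenyl)-3-(triisopropylsilyloxy)propan-2-yl]-5-methoxybenzaldehyde | COc1cc(C[C@H](CO[Si](C(C)C)(C(C)C)C(C)C)c2cc(C=O)cc(OC)c2O)ccc1O
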